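**Assumption:** Boc-D-alanine N-methoxy-N-methylamide (1) and 3-butenylmagnesium bromide (2, THF solution) are bought; the target is delivered as the free base.

## Retrosynthetic overview

1. Target 11 ⇐ N-Boc piperidine 10 by Boc removal.
2. C6–C1′ bond: visible-light decarboxylative radical alkylation of the N-acyliminium ion from N,O-acetal 6 with keto acid 9; this sets C6 cis to the C2 methyl.
3. 6 ⇐ piperidin-3-one 4 by substrate-controlled ketone reduction (sets C3) and acetylation.
4. 4 (the only ring, closed at N1–C6) ⇐ ozonolysis/cyclisation of alkenyl ketone 3 ⇐ Weinreb amide 1 (C2 from D-alanine) + Grignard 2.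
5. 9 ⇐ 12-bromododecanoic acid (7) + acetylacetone (8).

## Route

**Step 1**
Reactants: 1, tert-butyl N-[(2R)-1-[methoxy(methyl)amino]-1-oxopropan-2-yl]carbamate; 2, 3-butenylmagnesium bromide
Product: 3, tert-butyl N-[(2R)-3-oxohept-6-en-2-yl]carbamate
Conditions: 2 (2.5 equiv), THF, 0 °C → rt; aq NH4Cl
Reagents that add atoms: none beyond reactant 2 (C=CCC[Mg]Br supplies the butenyl group)
Why: Weinreb ketone synthesis; the chelated tetrahedral intermediate stops over-addition and α-epimerisation, so C2 (R) comes intact from D-alanine.

**Step 2**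
Reactants: 3, tert-butyl N-[(2R)-3-oxohept-6-en-2-yl]carbamate
Product: 4, tert-butyl (2R)-6-methoxy-2-methyl-3-oxopiperidine-1-carboxylate (C6 epimer mixture)
Conditions: O3, CH2Cl2/MeOH 4:1, −78 °C; Me2S, → rt; then PPTS (10 mol%), MeOH, rt
Reagents that add atoms: methanol, CO (supplies OCH3; the oxygen from ozone is lost as water)
Why: Criegee ozonolysis reveals the C6 aldehyde, the carbamate N–H closes the six-membered N-acyl hemiaminal, and mild acid exchanges OH for OMe; the C6 configuration is irrelevant because it is erased at the iminium stage.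

**Step 3**
Reactants: 4, tert-butyl (2R)-6-methoxy-2-methyl-3-oxopiperidine-1-carboxylate
Product: 5, tert-butyl (2R,3R)-3-hydroxy-6-methoxy-2-methylpiperidine-1-carboxylate
Conditions: L-Selectride, THF, −78 °C; NaOH/H2O2
Reagents that add atoms: none
Why: Substrate-controlled hydride reduction; A(1,3) strain with Boc holds the C2 methyl axial, so the bulky hydride attacks C3 anti to it and gives the 2,3-cis (3R) alcohol, as in cis-selective L-Selectride reductions of N-Boc-2-substituted piperidin-3-ones.

**Step 4**
Reactants: 5, tert-butyl (2R,3R)-3-hydroxy-6-methoxy-2-methylpiperidine-1-carboxylate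
Product: 6, tert-butyl (2R,3R)-3-acetoxy-6-methoxy-2-methylpiperidine-1-carboxylate
Conditions: Ac2O, Et3N, DMAP (cat.), CH2Cl2, 0 °C → rt
Reagents that add atoms: acetic anhydride, CC(=O)OC(C)=O
Why: Standard DMAP-catalysed O-acylation under basic conditions that leave the N,O-acetal and Boc group untouched.

**Step 5**
Reactants: 7, 12-bromododecanoic acid; 8, acetylacetone (pentane-2,4-dione)
Product: 9, 14-oxopentadecanoic acid
Conditions: K2CO3 (3 equiv), NaI (cat.), EtOH, reflux; then aq NaOH, rt; H3O+
Reagents that add atoms: none beyond reactant 8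
Why: C-alkylation of the β-diketone followed by in situ retro-Claisen deacetylation (alkylative deacylation) gives the methyl ketone directly.

**Step 6**
Reactants: 6, tert-butyl (2R,3R)-3-acetoxy-6-methoxy-2-methylpiperidine-1-carboxylate; 9, 14-oxopentadecanoic acid
Product: 10, tert-butyl (2R,3R,6S)-3-acetoxy-2-methyl-6-(13-oxotetradecyl)piperidine-1-carboxylate
Conditions: 9 (2 equiv), 3,6-di-tert-butyl-9-mesityl-10-phenylacridinium BF4 (5 mol%), 2,6-lutidine (0.3 equiv), HFIP/DCE 1:3, 4 Å MS, 450 nm LEDs, 0 °C, Ar
Reagents that add atoms: none beyond reactant 9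
Why: Proposed new method: HFIP ionises the N,O-acetal (loss of MeOH) to the N-Boc iminium ion paired with the carboxylate of 9; the excited acridinium (about +2.0 V) oxidises the carboxylate and CO2 loss gives the primary 13-oxotetradecyl radical, which adds in a polarity-matched way to cationic C6; the resulting carbamate radical cation is reduced by the acridine radical or by another carboxylate (SET chain), so the process is redox-neutral with MeOH and CO2 as the only by-products; the C2 methyl is pseudoaxial (A(1,3) strain with Boc) and axial attack syn to it gives the 2,6-cis (6S) product, by the same model as nucleophile additions to such ions; closest known reaction types are tin-mediated alkyl-radical addition to electrogenerated N-acyliminium "cation pools" and photoredox decarboxylative (Minisci-type) radical additions to iminium/heteroarenium ions.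

**Step 7**
Reactants: 10, tert-butyl (2R,3R,6S)-3-acetoxy-2-methyl-6-(13-oxotetradecyl)piperidine-1-carboxylate
Product: 11, (−)-3-O-acetylspectaline, (2R,3R,6S)-2-methyl-6-(13-oxotetradecyl)piperidin-3-yl acetate
Conditions: TFA/CH2Cl2 1:4, 0 °C; cold aq NaHCO3
Reagents that add atoms: none
Why: Acidolytic Boc cleavage leaves the acetate, ketone and all three stereocentres untouched; cold, brief neutralisation limits O→N acetyl migration.

## Compound list

1 | tert-butyl N-[(2R)-1-[methoxy(methyl)amino]-1-oxopropan-2-yl]carbamate (Boc-D-Ala Weinreb amide) | C[C@@H](NC(=O)OC(C)(C)C)C(=O)N(C)OC | starting material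
2 | 3-butenylmagnesium bromide | C=CCC[Mg]Br | starting material
3 | tert-butyl N-[(2R)-3-oxohept-6-en-2-yl]carbamate | C[C@@H](NC(=O)OC(C)(C)C)C(=O)CCC=C | intermediate
4 | tert-butyl (2R)-6-methoxy-2-methyl-3-oxopiperidine-1-carboxylate (C6 epimers) | COC1CCC(=O)[C@@H](C)N1C(=O)OC(C)(C)C | intermediate
5 | tert-butyl (2R,3R)-3-hydroxy-6-methoxy-2-methylpiperidine-1-carboxylate | COC1CC[C@@H](O)[C@@H](C)N1C(=O)OC(C)(C)C | intermediate
6 | tert-butyl (2R,3R)-3-acetoxy-6-methoxy-2-methylpiperidine-1-carboxylate | COC1CC[C@@H](OC(C)=O)[C@@H](C)N1C(=O)OC(C)(C)C | intermediate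
7 | 12-bromododecanoic acid | OC(=O)CCCCCCCCCCCBr | starting material
8 | acetylacetone (pentane-2,4-dione) | CC(=O)CC(C)=O | starting material
9 | 14-oxopentadecanoic acid | CC(=O)CCCCCCCCCCCCC(=O)O | intermediate
10 | tert-butyl (2R,3R,6S)-3-acetoxy-2-methyl-6-(13-oxotetradecyl)piperidine-1-carboxylate | CC(=O)CCCCCCCCCCCC[C@H]1CC[C@@H](OC(C)=O)[C@@H](C)N1C(=O)OC(C)(C)C | intermediate
11 | (2R,3R,6S)-2-methyl-6-(13-oxotetradecyl)piperidin-3-yl acetate, (−)-3-O-acetylspectaline | CC(=O)CCCCCCCCCCCC[C@H]1CC[C@@H](OC(C)=O)[C@@H](C)N1 | target

## Summary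

Total steps: 7. Longest linear sequence: 6 (steps 1–4, 6, 7 from compound 1).

Steps most likely to fail:

1. **Step 6 (proposed new method).** Risks are inefficient radical capture by the low-concentration iminium ion, over-oxidation, and weaker cis selectivity than with two-electron nucleophiles. Fallback (known chemistry): BF3·OEt2/allyltrimethylsilane amidoalkylation of 6 (established 2,6-cis selectivity), Ru-catalysed cross-metathesis of the 6-allyl piperidine with tridec-12-en-2-one, H2/Pd-C, then step 7.
2. **Step 2.** The γ-keto aldehyde can divert to the furan or a 2,5-dimethoxytetrahydrofuran, and C2 can epimerise under acid. Fallback: drive the keto aldehyde fully to (R)-N-Boc-1-(furan-2-yl)ethylamine (Paal–Knorr), run the known aza-Achmatowicz rearrangement (NBS or m-CPBA, then MeOH/H+) to the 6-methoxy-2H-pyridin-3(6H)-one, and hydrogenate the enone C=C (H2, Pd/C) to reach 4.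
3. **Step 3.** The C6-epimeric mixture may erode the cis selectivity of the reduction. Fallback: separate any 2,3-trans (3S) alcohol and convert it by Mitsunobu inversion with acetic acid (PPh3, DIAD) directly into acetate 6, so both diastereomers converge.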